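**Retrosynthetic overview**
- Target ⇐ acidolytic removal of six 4-methoxybenzyl (PMB) groups (five ethers, one ester) from the fully protected compound.
- C4 side chain ⇐ Heck coupling (C–C) of a 4-bromo-2,3-dihydrobenzofuran with the acrylate of PMB-protected (R)-danshensu; the lactate centre comes from the chiral pool and is never touched.
- Key disconnection, the C2–O bond of the dihydrofuran ring ⇐ a 3-arylidenebenzofuran-2(3H)-one (isoaurone): a chiral isothiourea moves the lactone aryloxide from the acyl carbon to the benzylic carbon while methanol takes the acyl group. This gives the ring, C2/C3 and the C3 methyl ester in one operation.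
- Isoaurone ⇐ Knoevenagel condensation of 4-bromo-7-hydroxybenzofuran-2(3H)-one with protected protocatechualdehyde; the lactone ⇐ 2,3-dimethoxyphenylacetic acid (demethylation, para-bromination).
- Ring order: the three benzene rings are bought; the five-membered lactone is closed first as a temporary ring, then opened and re-closed as the dihydrofuran by the C–O step.

Assumption: sodium (R)-danshensu is bought as the bulk salt; the isothiourea enantiomer in step 6 that delivers the 2S series is fixed in the first run (both are commercial).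

**Step 1**
Reactants: 1 2,3-dimethoxyphenylacetic acid
Product: 3 7-hydroxybenzofuran-2(3H)-one, via 2,3-dihydroxyphenylacetic acid 2 (not isolated)
Conditions: BBr3 (3 equiv), CH2Cl2, −78 °C → rt; H2O; then TsOH·H2O (5 mol %), PhMe, reflux (Dean–Stark)
Reagents that add atoms: none
Why: Lewis-acid O-demethylation of both aryl methyl ethers, then acid-catalysed lactonisation in which only the 2-OH can close the five-membered ring, leaving the 3-OH as the single free phenol; no stereocentre.

**Step 2**
Reactants: 3 7-hydroxybenzofuran-2(3H)-one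
Product: 4 4-bromo-7-hydroxybenzofuran-2(3H)-one
Conditions: NBS (1.0 equiv), MeCN, −20 → 0 °C, dark
Reagents that add atoms: N-bromosuccinimide, O=C1CCC(=O)N1Br
Why: Electrophilic aromatic bromination goes para to the free phenol (C4) because the acyloxy oxygen is a much weaker director, and cold, dark, ionic conditions leave the enolisable C3 methylene alone.

**Step 3**
Reactants: 5 3,4-dihydroxybenzaldehyde
Product: 6 3,4-bis[(4-methoxybenzyl)oxy]benzaldehyde
Conditions: 4-methoxybenzyl chloride (2.3 equiv), K2CO3, DMF, 60 °C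
Reagents that add atoms: 4-methoxybenzyl chloride, COc1ccc(CCl)cc1
Why: Williamson ether synthesis on both phenoxides; the aldehyde is inert to carbonate.

**Step 4**
Reactants: 4 4-bromo-7-hydroxybenzofuran-2(3H)-one; 6 3,4-bis[(4-methoxybenzyl)oxy]benzaldehyde
Product: 7 (Z)-4-bromo-3-{3,4-bis[(4-methoxybenzyl)oxy]benzylidene}-7-hydroxybenzofuran-2(3H)-one
Conditions: Et3N (0.5 equiv), 4 Å molecular sieves, MeCN, 60 °C; crystallisation
Reagents that add atoms: none
Why: Knoevenagel condensation of the acidic lactone methylene with the aldehyde under a tertiary amine (a secondary amine would aminolyse the lactone); the peri-bromine pushes the aryl group to the carbonyl side, so the Z isomer is expected and is purified by crystallisation.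

**Step 5**
Reactants: 7 (Z)-4-bromo-3-{3,4-bis[(4-methoxybenzyl)oxy]benzylidene}-7-hydroxybenzofuran-2(3H)-one
Product: 8 (Z)-4-bromo-3-{3,4-bis[(4-methoxybenzyl)oxy]benzylidene}-7-[(4-methoxybenzyl)oxy]benzofuran-2(3H)-one
Conditions: 4-methoxybenzyl chloride (1.2 equiv), K2CO3, acetone, 45 °C
Reagents that add atoms: 4-methoxybenzyl chloride, COc1ccc(CCl)cc1
Why: Williamson O-alkylation of the only acidic site left; it is placed after step 4 because lactone 4 itself would be C-alkylated at its more acidic methylene.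

**Step 6**
Reactants: 8 (Z)-4-bromo-3-{3,4-bis[(4-methoxybenzyl)oxy]benzylidene}-7-[(4-methoxybenzyl)oxy]benzofuran-2(3H)-one
Product: 10 methyl (2S,3S)-4-bromo-2-{3,4-bis[(4-methoxybenzyl)oxy]phenyl}-7-[(4-methoxybenzyl)oxy]-2,3-dihydrobenzofuran-3-carboxylate, via cis-(2S,3R) epimer 9 (not isolated)
Conditions: HyperBTM [cis-3-isopropyl-2-phenyl-3,4-dihydro-2H-benzo[4,5]thiazolo[3,2-a]pyrimidine] (10 mol %, enantiomer giving (2S,3S)-10), MeOH (1.5 equiv, added over 6 h), PhMe, −20 °C → rt; then DBU (10 mol %), 0 °C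
Reagents that add atoms: methanol, CO
Why: Proposed new method: an isothiourea acyl-transfer relay in which the lactone is the activated aryl ester — N-acylation of the catalyst opens 8 to an α,β-unsaturated acyl isothiouronium whose own C7a aryloxide, held as counter-ion, adds to the β-carbon (5-endo oxa-Michael) on the face left open by the catalyst's pseudo-axial phenyl group, forming the C2–O bond and setting C2 = S; the ammonium enolate is C-protonated and methanol releases the catalyst as the methyl ester, so the energy of the aryl ester pays for a closure the free phenol ester does not undergo, and the weakly basic catalyst cannot reopen the product; the closest known reaction type is isothiourea-catalysed Michael addition to unsaturated acyl ammonium ions generated from aryl esters with aryloxide (or thiolate) rebound, here with the rebound at the β-carbon instead of the acyl carbon; kinetic protonation anti to the aryl group should give mainly the cis ester, which catalytic DBU equilibrates at C3 to the more stable trans (2S,3S) isomer (a known epimerisation for this ring system).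

**Step 7**
Reactants: 11 sodium (R)-3-(3,4-dihydroxyphenyl)-2-hydroxypropanoate (sodium danshensu)
Product: 12 4-methoxybenzyl (R)-3-{3,4-bis[(4-methoxybenzyl)oxy]phenyl}-2-hydroxypropanoate
Conditions: 4-methoxybenzyl chloride (3.3 equiv), K2CO3, DMF, 25–40 °C
Reagents that add atoms: 4-methoxybenzyl chloride, COc1ccc(CCl)cc1
Why: SN2 alkylation of the carboxylate and both phenoxides (ester alkylation plus Williamson); carbonate does not deprotonate the secondary alcohol and the stereocentre is not involved.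

**Step 8**
Reactants: 12 4-methoxybenzyl (R)-3-{3,4-bis[(4-methoxybenzyl)oxy]phenyl}-2-hydroxypropanoate
Product: 13 4-methoxybenzyl (R)-2-(acryloyloxy)-3-{3,4-bis[(4-methoxybenzyl)oxy]phenyl}propanoate
Conditions: acryloyl chloride (1.3 equiv), Et3N, CH2Cl2, −20 → 0 °C
Reagents that add atoms: acryloyl chloride, C=CC(=O)Cl
Why: O-acylation of the secondary alcohol with an acid chloride and amine base at low temperature, too mild to epimerise the α-centre.

**Step 9**
Reactants: 10 methyl (2S,3S)-4-bromo-2-{3,4-bis[(4-methoxybenzyl)oxy]phenyl}-7-[(4-methoxybenzyl)oxy]-2,3-dihydrobenzofuran-3-carboxylate; 13 4-methoxybenzyl (R)-2-(acryloyloxy)-3-{3,4-bis[(4-methoxybenzyl)oxy]phenyl}propanoate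
Product: 14 4-methoxybenzyl (R)-3-{3,4-bis[(4-methoxybenzyl)oxy]phenyl}-2-{[(E)-3-{(2S,3S)-2-{3,4-bis[(4-methoxybenzyl)oxy]phenyl}-3-(methoxycarbonyl)-7-[(4-methoxybenzyl)oxy]-2,3-dihydrobenzofuran-4-yl}acryloyl]oxy}propanoate
Conditions: Pd2(dba)3 (2.5 mol %), [HP(t-Bu)3]BF4 (10 mol %), Cy2NMe (1.5 equiv), 1,4-dioxane, 70 °C
Reagents that add atoms: none
Why: Mizoroki–Heck reaction — oxidative addition of the aryl bromide to zerovalent palladium carrying the bulky electron-rich phosphine, syn-insertion of the acrylate and syn-β-hydride elimination give the E-alkene, and the hindered amine is too weak to enolise C3 (already the stable trans isomer) or the lactate centre.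

**Step 10**
Reactants: 14 the hexa-PMB compound from step 9
Product: 15 monomethyl lithospermate, (R)-3-(3,4-dihydroxyphenyl)-2-{[(E)-3-{(2S,3S)-2-(3,4-dihydroxyphenyl)-7-hydroxy-3-(methoxycarbonyl)-2,3-dihydrobenzofuran-4-yl}acryloyl]oxy}propanoic acid
Conditions: TFA–CH2Cl2 (1:4), C6HMe5 (20 equiv), 0 °C → rt; reversed-phase chromatography (0.1 % HCO2H)
Reagents that add atoms: none
Why: Acidolysis (SN1) of the five PMB ethers and the PMB ester with irreversible Friedel–Crafts capture of the PMB cation by pentamethylbenzene; the methyl ester, cinnamate ester and alkene are inert, the C2–O bond is deactivated by the adjacent ester, and no stereocentre is touched.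

**Compound list**
1 | 2,3-dimethoxyphenylacetic acid | COc1cccc(CC(=O)O)c1OC | starting material
2 | 2,3-dihydroxyphenylacetic acid | OC(=O)Cc1cccc(O)c1O | intermediate
3 | 7-hydroxybenzofuran-2(3H)-one | O=C1Cc2cccc(O)c2O1 | intermediate
4 | 4-bromo-7-hydroxybenzofuran-2(3H)-one | O=C1Cc2c(Br)ccc(O)c2O1 | intermediate
5 | 3,4-dihydroxybenzaldehyde | O=Cc1ccc(O)c(O)c1 | starting material
6 | 3,4-bis[(4-methoxybenzyl)oxy]benzaldehyde | O=Cc1ccc(OCc2ccc(OC)cc2)c(OCc2ccc(OC)cc2)c1 | intermediate
7 | (Z)-4-bromo-3-{3,4-bis[(4-methoxybenzyl)oxy]benzylidene}-7-hydroxybenzofuran-2(3H)-one | O=C1Oc2c(O)ccc(Br)c2/C1=C/c1ccc(OCc2ccc(OC)cc2)c(OCc2ccc(OC)cc2)c1 | intermediate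
8 | (Z)-4-bromo-3-{3,4-bis[(4-methoxybenzyl)oxy]benzylidene}-7-[(4-methoxybenzyl)oxy]benzofuran-2(3H)-one | O=C1Oc2c(OCc3ccc(OC)cc3)ccc(Br)c2/C1=C/c1ccc(OCc2ccc(OC)cc2)c(OCc2ccc(OC)cc2)c1 | intermediate
9 | methyl (2S,3R)-4-bromo-2-{3,4-bis[(4-methoxybenzyl)oxy]phenyl}-7-[(4-methoxybenzyl)oxy]-2,3-dihydrobenzofuran-3-carboxylate (cis) | COC(=O)[C@@H]1c2c(Br)ccc(OCc3ccc(OC)cc3)c2O[C@@H]1c1ccc(OCc2ccc(OC)cc2)c(OCc2ccc(OC)cc2)c1 | intermediate
10 | methyl (2S,3S)-4-bromo-2-{3,4-bis[(4-methoxybenzyl)oxy]phenyl}-7-[(4-methoxybenzyl)oxy]-2,3-dihydrobenzofuran-3-carboxylate (trans) | COC(=O)[C@H]1c2c(Br)ccc(OCc3ccc(OC)cc3)c2O[C@@H]1c1ccc(OCc2ccc(OC)cc2)c(OCc2ccc(OC)cc2)c1 | intermediate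
11 | sodium (R)-3-(3,4-dihydroxyphenyl)-2-hydroxypropanoate | O[C@H](Cc1ccc(O)c(O)c1)C(=O)[O-].[Na+] | starting material
12 | 4-methoxybenzyl (R)-3-{3,4-bis[(4-methoxybenzyl)oxy]phenyl}-2-hydroxypropanoate | O[C@H](Cc1ccc(OCc2ccc(OC)cc2)c(OCc2ccc(OC)cc2)c1)C(=O)OCc1ccc(OC)cc1 | intermediate
13 | 4-methoxybenzyl (R)-2-(acryloyloxy)-3-{3,4-bis[(4-methoxybenzyl)oxy]phenyl}propanoate | C=CC(=O)O[C@H](Cc1ccc(OCc2ccc(OC)cc2)c(OCc2ccc(OC)cc2)c1)C(=O)OCc1ccc(OC)cc1 | intermediate
14 | hexa-PMB monomethyl lithospermate (name as in step 9) | COC(=O)[C@H]1c2c(/C=C/C(=O)O[C@H](Cc3ccc(OCc4ccc(OC)cc4)c(OCc4ccc(OC)cc4)c3)C(=O)OCc3ccc(OC)cc3)ccc(OCc3ccc(OC)cc3)c2O[C@@H]1c1ccc(OCc2ccc(OC)cc2)c(OCc2ccc(OC)cc2)c1 | intermediate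
15 | monomethyl lithospermate | COC(=O)[C@H]1c2c(/C=C/C(=O)O[C@H](Cc3ccc(O)c(O)c3)C(=O)O)ccc(O)c2O[C@@H]1c1ccc(O)c(O)c1 | target

**Step count and risks**
Total steps: 10. Longest linear sequence: 7 (steps 1, 2, 4, 5, 6, 9, 10 from 1).

Step 6 is the most likely to fail, because it is a new reaction. The α-aryl acyl isothiouronium may form slowly, methanol may intercept it before the oxa-Michael step and give the open phenol ester, or the ee may be low (10 has no remote stereocentre, so ee is read by chiral HPLC and can be raised by crystallisation). The fallback uses known chemistry only, sets out from 4 and 6 and comes back at 9. The ring is built by the established enantioselective rhodium-carbene insertion of an aryldiazoacetate into a benzylic ether C–H bond. Phenol 4 is protected under acid catalysis with 4-methoxybenzyl 2,2,2-trichloroacetimidate (La(OTf)3 cat., toluene) as 4-bromo-7-[(4-methoxybenzyl)oxy]benzofuran-2(3H)-one F1. Aldehyde 6 is reduced with NaBH4 (THF–MeOH) to {3,4-bis[(4-methoxybenzyl)oxy]phenyl}methanol F2. F1 is opened with MeOH and catalytic Et3N to methyl 2-{6-bromo-2-hydroxy-3-[(4-methoxybenzyl)oxy]phenyl}acetate F3, which is etherified with F2 under Mitsunobu conditions (PPh3, DIAD, THF) to methyl 2-[6-bromo-2-({3,4-bis[(4-methoxybenzyl)oxy]phenyl}methoxy)-3-[(4-methoxybenzyl)oxy]phenyl]acetate F4. Diazo transfer (4-acetamidobenzenesulfonyl azide, DBU, MeCN) gives methyl 2-diazo-2-[6-bromo-2-({3,4-bis[(4-methoxybenzyl)oxy]phenyl}methoxy)-3-[(4-methoxybenzyl)oxy]phenyl]acetate F5. Rh2(PTTL)4 [dirhodium tetrakis(N-phthaloyl-tert-leucinate)] (1 mol %, toluene, −60 °C; catalyst enantiomer chosen for the 2S product series) then gives cis ester 9, which is epimerised to 10 with catalytic NaOMe in MeOH.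

Step 9 is next, because the bromide is electron-rich and sits beside the ester-bearing stereocentre, and the amine base at 70 °C could erode the lactate centre. The fallback sets out from 12 (with 10) and comes back at 14 by a Stille coupling with no amine base. Alcohol 12 is esterified with (E)-3-(tributylstannyl)acrylic acid (DCC, DMAP, CH2Cl2) to 4-methoxybenzyl (R)-3-{3,4-bis[(4-methoxybenzyl)oxy]phenyl}-2-{[(E)-3-(tributylstannyl)acryloyl]oxy}propanoate F6. F6 is coupled with 10 (Pd[P(t-Bu)3]2, CsF, dioxane, 60 °C) to give 14 with the E geometry already fixed in the stannane.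

Step 4 is third, because the lactone can be opened or self-condense under base, the electron-rich aldehyde is sluggish, and an E/Z mixture may form. The fallback sets out from 4 and 6 and comes back at 7 by a directed aldol followed by acid dehydration. The boron enolate of 4 (Bu2BOTf 2.2 equiv, i-Pr2NEt, CH2Cl2, −78 °C; the phenol is borylated in passing) adds to 6 to give 4-bromo-3-({3,4-bis[(4-methoxybenzyl)oxy]phenyl}(hydroxy)methyl)-7-hydroxybenzofuran-2(3H)-one F7 as a diastereomer mixture. F7 is dehydrated with PPTS in toluene at 60 °C to 7.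

**Further compounds**
F1 | step 6 | 4-bromo-7-[(4-methoxybenzyl)oxy]benzofuran-2(3H)-one | O=C1Cc2c(Br)ccc(OCc3ccc(OC)cc3)c2O1
F2 | step 6 | {3,4-bis[(4-methoxybenzyl)oxy]phenyl}methanol | OCc1ccc(OCc2ccc(OC)cc2)c(OCc2ccc(OC)cc2)c1
F3 | step 6 | methyl 2-{6-bromo-2-hydroxy-3-[(4-methoxybenzyl)oxy]phenyl}acetate | COC(=O)Cc1c(Br)ccc(OCc2ccc(OC)cc2)c1O
F4 | step 6 | methyl 2-[6-bromo-2-({3,4-bis[(4-methoxybenzyl)oxy]phenyl}methoxy)-3-[(4-methoxybenzyl)oxy]phenyl]acetate | COC(=O)Cc1c(Br)ccc(OCc2ccc(OC)cc2)c1OCc1ccc(OCc2ccc(OC)cc2)c(OCc2ccc(OC)cc2)c1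
F5 | step 6 | methyl 2-diazo-2-[6-bromo-2-({3,4-bis[(4-methoxybenzyl)oxy]phenyl}methoxy)-3-[(4-methoxybenzyl)oxy]phenyl]acetate | COC(=O)C(=[N+]=[N-])c1c(Br)ccc(OCc2ccc(OC)cc2)c1OCc1ccc(OCc2ccc(OC)cc2)c(OCc2ccc(OC)cc2)c1
F6 | step 9 | 4-methoxybenzyl (R)-3-{3,4-bis[(4-methoxybenzyl)oxy]phenyl}-2-{[(E)-3-(tributylstannyl)acryloyl]oxy}propanoate | CCCC[Sn](CCCC)(CCCC)/C=C/C(=O)O[C@H](Cc1ccc(OCc2ccc(OC)cc2)c(OCc2ccc(OC)cc2)c1)C(=O)OCc1ccc(OC)cc1
F7 | step 4 | 4-bromo-3-({3,4-bis[(4-methoxybenzyl)oxy]phenyl}(hydroxy)methyl)-7-hydroxybenzofuran-2(3H)-one (mixture of diastereomers) | O=C1Oc2c(O)ccc(Br)c2C1C(O)c1ccc(OCc2ccc(OC)cc2)c(OCc2ccc(OC)cc2)c1
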